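Ring C is left open until the end and is closed by joining C2 to C3. C3 lies between the C4 ketone and ring B, which makes it the site of a donor/acceptor carbene, and C2 is an oxygen-bound CH2, so it can start as the ortho-methoxy group on ring A of an open-chain deoxybenzoin. A chiral dirhodium carboxylate turns α-aryl-α-diazo ketone 12 into a carbenoid that inserts into a C–H bond of that methoxy group: one operation forms C2–C3, closes ring C and sets the C3 stereocentre. Diazo ketone 12 comes from Pd-catalysed α-arylation of an acetophenone with a ring B bromide whose 1,1-dimethylallyl group is installed by Claisen rearrangement, then diazo transfer.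

Key step: step 10

Assumption: the stereocentre is C3 of the chroman-4-one and is S; the catalyst's sense of induction in step 10 is to be established on the first run.

Step 1
Reactants: 1 2,2-dimethyl-1,3-benzodioxol-4-ol
Product: 2 2,2-dimethyl-4-[(3-methylbut-2-en-1-yl)oxy]-1,3-benzodioxole
Conditions: prenyl bromide, K2CO3, acetone, reflux
Reagents that add atoms: prenyl bromide (1-bromo-3-methylbut-2-ene), CC(C)=CCBr
Why: Williamson ether synthesis; the acetonide leaves only one phenol free, so the allylic bromide is taken up by SN2 at the oxygen that later becomes the 4'-methoxy oxygen.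

Step 2
Reactants: 2 2,2-dimethyl-4-[(3-methylbut-2-en-1-yl)oxy]-1,3-benzodioxole
Product: 4 2,2-dimethyl-5-(2-methylbut-3-en-2-yl)-1,3-benzodioxol-4-ol, via ortho-dienone 3 (not isolated)
Conditions: PhNEt2, 190 °C, sealed tube, argon
Reagents that add atoms: none
Why: Aromatic Claisen rearrangement; the [3,3] shift delivers the allyl unit with inversion to C5, the only free ortho position, so the 1,1-dimethylallyl group appears next to the oxygen, and tautomerisation of the dienone restores the phenol.

Step 3
Reactants: 4 2,2-dimethyl-5-(2-methylbut-3-en-2-yl)-1,3-benzodioxol-4-ol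
Product: 5 4-methoxy-2,2-dimethyl-5-(2-methylbut-3-en-2-yl)-1,3-benzodioxole
Conditions: MeI, K2CO3, DMF, 25 °C
Reagents that add atoms: iodomethane, CI
Why: Williamson O-methylation; the small electrophile should reach the hindered phenoxide, and the cyclic ketal rules out any migration of the neighbouring protecting group.

Step 4
Reactants: 5 4-methoxy-2,2-dimethyl-5-(2-methylbut-3-en-2-yl)-1,3-benzodioxole
Product: 6 7-bromo-4-methoxy-2,2-dimethyl-5-(2-methylbut-3-en-2-yl)-1,3-benzodioxole
Conditions: NBS (1.0 equiv), MeCN, 0 °C, dark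
Reagents that add atoms: N-bromosuccinimide, O=C1CCC(=O)N1Br
Why: Electrophilic aromatic bromination should go to C7, para to the methoxy group and ortho to a dioxole oxygen, because C6 is shielded by the adjacent quaternary carbon; the monosubstituted alkene has no allylic hydrogen and is far less nucleophilic than the trioxygenated ring.

Step 5
Reactants: 6 7-bromo-4-methoxy-2,2-dimethyl-5-(2-methylbut-3-en-2-yl)-1,3-benzodioxole
Product: 7 6-bromo-3-methoxy-4-(2-methylbut-3-en-2-yl)benzene-1,2-diol
Conditions: aq. HCl (3 M), MeOH, 60 °C, degassed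
Reagents that add atoms: none
Why: Acid-catalysed ketal hydrolysis through the oxocarbenium ion frees the catechol; dilute aqueous acid should not protonate the monosubstituted alkene, and no stereocentre or ketone is present yet.

Step 6
Reactants: 7 6-bromo-3-methoxy-4-(2-methylbut-3-en-2-yl)benzene-1,2-diol
Product: 8 1-bromo-2,3-bis(tert-butyldimethylsilyloxy)-4-methoxy-5-(2-methylbut-3-en-2-yl)benzene
Conditions: TBSCl (3 equiv), imidazole, DMF, 25 °C
Reagents that add atoms: tert-butyldimethylsilyl chloride, CC(C)(C)[Si](C)(C)Cl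
Why: Imidazole-promoted silylation of both phenols; the silyl ethers carry no C–H bond α to oxygen, which is what the later carbenoid step requires, and they come off with fluoride at the end.

Step 7
Reactants: 9 1-(4-hydroxy-2-methoxyphenyl)ethan-1-one
Product: 10 1-[4-(tert-butyldimethylsilyloxy)-2-methoxyphenyl]ethan-1-one
Conditions: TBSCl, imidazole, DMF, 25 °C
Reagents that add atoms: tert-butyldimethylsilyl chloride, CC(C)(C)[Si](C)(C)Cl
Why: Standard silylation of the single phenol; the ortho-methoxy group is kept as the future C2.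

Step 8
Reactants: 8 1-bromo-2,3-bis(tert-butyldimethylsilyloxy)-4-methoxy-5-(2-methylbut-3-en-2-yl)benzene; 10 1-[4-(tert-butyldimethylsilyloxy)-2-methoxyphenyl]ethan-1-one
Product: 11 2-[2,3-bis(tert-butyldimethylsilyloxy)-4-methoxy-5-(2-methylbut-3-en-2-yl)phenyl]-1-[4-(tert-butyldimethylsilyloxy)-2-methoxyphenyl]ethan-1-one
Conditions: Pd2(dba)3 (2 mol %), XPhos, K3PO4, toluene, 90 °C
Reagents that add atoms: none
Why: Buchwald–Hartwig ketone α-arylation (oxidative addition of zerovalent palladium into C–Br, exchange with the potassium enolate of 10, reductive elimination); the more acidic and more hindered product enolate should stop a second arylation, and the weak insoluble base spares the silyl ethers.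

Step 9
Reactants: 11 2-[2,3-bis(tert-butyldimethylsilyloxy)-4-methoxy-5-(2-methylbut-3-en-2-yl)phenyl]-1-[4-(tert-butyldimethylsilyloxy)-2-methoxyphenyl]ethan-1-one
Product: 12 2-[2,3-bis(tert-butyldimethylsilyloxy)-4-methoxy-5-(2-methylbut-3-en-2-yl)phenyl]-1-[4-(tert-butyldimethylsilyloxy)-2-methoxyphenyl]-2-diazoethan-1-one
Conditions: p-ABSA, DBU, dry MeCN, 0 to 25 °C
Reagents that add atoms: 4-acetamidobenzenesulfonyl azide, CC(=O)Nc1ccc(cc1)S(=O)(=O)N=[N+]=[N-]
Why: Regitz diazo transfer; the DBU enolate of the benzylic, ketone-activated methylene attacks the terminal azide nitrogen and the triazene collapses to the diazo ketone and the sulfonamide.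

Step 10
Reactants: 12 2-[2,3-bis(tert-butyldimethylsilyloxy)-4-methoxy-5-(2-methylbut-3-en-2-yl)phenyl]-1-[4-(tert-butyldimethylsilyloxy)-2-methoxyphenyl]-2-diazoethan-1-one
Product: 13 (3S)-3-[2,3-bis(tert-butyldimethylsilyloxy)-4-methoxy-5-(2-methylbut-3-en-2-yl)phenyl]-7-(tert-butyldimethylsilyloxy)-2,3-dihydro-4H-chromen-4-one
Conditions: Rh2(PTAD)4 (dirhodium tetrakis[(1-adamantyl)(N-phthalimido)acetate], 1 mol %) in the antipode that leads to (3S)-13, CH2Cl2, slow addition of 12 at high dilution, 25 to 40 °C
Reagents that add atoms: none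
Why: The dirhodium tetracarboxylate expels N2 from 12 to give an electrophilic donor/acceptor carbenoid at C3, which inserts into a C–H bond of the ring A methoxy group through a concerted, hydride-transfer-like three-centre transition state that forms C2–C3 and C3–H together. The closest known reaction type is the intramolecular dirhodium-carbenoid C–H insertion α to the ether oxygen of 2-alkoxyaryl diazo ketones, which gives chroman-4-ones, taken together with the C–H insertion chemistry of α-aryl-α-diazo ketones. Ring C closes as a six-membered ring by 1,6-insertion, the tether C4–C4a–C8a–O1 holding the methoxy carbon over the carbenoid carbon. C3 is the only new stereocentre and is set under catalyst control, the chiral phthalimido carboxylate ligands shielding one face of the carbenoid as the C–H bond approaches. The step needs chemoselectivity for the methoxy C–H: ring B offers no C–H α to oxygen within reach (silyl ethers at O2' and O3'; the 4'-methoxy and the vinyl group are out of range), attack by the methoxy oxygen gives an oxonium ylide that has no easy exit for a methyl group and should revert, and slow addition suppresses carbene dimerisation and intermolecular cyclopropanation. The conditions are neutral, so the enolisable C3–H should not be scrambled.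

Step 11
Reactants: 13 (3S)-3-[2,3-bis(tert-butyldimethylsilyloxy)-4-methoxy-5-(2-methylbut-3-en-2-yl)phenyl]-7-(tert-butyldimethylsilyloxy)-2,3-dihydro-4H-chromen-4-one
Product: 14 (3S)-3-[2,3-dihydroxy-4-methoxy-5-(2-methylbut-3-en-2-yl)phenyl]-7-hydroxy-2,3-dihydro-4H-chromen-4-one
Conditions: TBAF, AcOH (1:1, 3.5 equiv), THF, 0 °C
Reagents that add atoms: none
Why: Fluoride cleaves the three aryl O–Si bonds; the acetic acid buffer protonates the phenoxides at once, so the C3–H (α to the ketone and benzylic) should not be enolised, and strong acid, which would dehydrate the 2'-hydroxy ketone, is avoided.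

Compound list
1 | 2,2-dimethyl-1,3-benzodioxol-4-ol | CC1(C)Oc2cccc(O)c2O1 | starting material
2 | 2,2-dimethyl-4-[(3-methylbut-2-en-1-yl)oxy]-1,3-benzodioxole | CC(C)=CCOc1cccc2OC(C)(C)Oc12 | intermediate
3 | 2,2-dimethyl-5-(2-methylbut-3-en-2-yl)-1,3-benzodioxol-4(5H)-one (ortho-dienone, racemic) | C=CC(C)(C)C1C=CC2=C(OC(C)(C)O2)C1=O | intermediate (not isolated)
4 | 2,2-dimethyl-5-(2-methylbut-3-en-2-yl)-1,3-benzodioxol-4-ol | C=CC(C)(C)c1ccc2OC(C)(C)Oc2c1O | intermediate
5 | 4-methoxy-2,2-dimethyl-5-(2-methylbut-3-en-2-yl)-1,3-benzodioxole | C=CC(C)(C)c1ccc2OC(C)(C)Oc2c1OC | intermediate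
6 | 7-bromo-4-methoxy-2,2-dimethyl-5-(2-methylbut-3-en-2-yl)-1,3-benzodioxole | C=CC(C)(C)c1cc(Br)c2OC(C)(C)Oc2c1OC | intermediate
7 | 6-bromo-3-methoxy-4-(2-methylbut-3-en-2-yl)benzene-1,2-diol | C=CC(C)(C)c1cc(Br)c(O)c(O)c1OC | intermediate
8 | 1-bromo-2,3-bis(tert-butyldimethylsilyloxy)-4-methoxy-5-(2-methylbut-3-en-2-yl)benzene | C=CC(C)(C)c1cc(Br)c(O[Si](C)(C)C(C)(C)C)c(O[Si](C)(C)C(C)(C)C)c1OC | intermediate
9 | 1-(4-hydroxy-2-methoxyphenyl)ethan-1-one | CC(=O)c1ccc(O)cc1OC | starting material
10 | 1-[4-(tert-butyldimethylsilyloxy)-2-methoxyphenyl]ethan-1-one | CC(=O)c1ccc(O[Si](C)(C)C(C)(C)C)cc1OC | intermediate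
11 | 2-[2,3-bis(tert-butyldimethylsilyloxy)-4-methoxy-5-(2-methylbut-3-en-2-yl)phenyl]-1-[4-(tert-butyldimethylsilyloxy)-2-methoxyphenyl]ethan-1-one | C=CC(C)(C)c1cc(CC(=O)c2ccc(O[Si](C)(C)C(C)(C)C)cc2OC)c(O[Si](C)(C)C(C)(C)C)c(O[Si](C)(C)C(C)(C)C)c1OC | intermediate
12 | 2-[2,3-bis(tert-butyldimethylsilyloxy)-4-methoxy-5-(2-methylbut-3-en-2-yl)phenyl]-1-[4-(tert-butyldimethylsilyloxy)-2-methoxyphenyl]-2-diazoethan-1-one | C=CC(C)(C)c1cc(C(=[N+]=[N-])C(=O)c2ccc(O[Si](C)(C)C(C)(C)C)cc2OC)c(O[Si](C)(C)C(C)(C)C)c(O[Si](C)(C)C(C)(C)C)c1OC | intermediate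
13 | (3S)-3-[2,3-bis(tert-butyldimethylsilyloxy)-4-methoxy-5-(2-methylbut-3-en-2-yl)phenyl]-7-(tert-butyldimethylsilyloxy)-2,3-dihydro-4H-chromen-4-one | C=CC(C)(C)c1cc([C@H]2COc3cc(O[Si](C)(C)C(C)(C)C)ccc3C2=O)c(O[Si](C)(C)C(C)(C)C)c(O[Si](C)(C)C(C)(C)C)c1OC | intermediate
14 | (3S)-3-[2,3-dihydroxy-4-methoxy-5-(2-methylbut-3-en-2-yl)phenyl]-7-hydroxy-2,3-dihydro-4H-chromen-4-one | C=CC(C)(C)c1cc([C@H]2COc3cc(O)ccc3C2=O)c(O)c(O)c1OC | target

Total step count: 11
Longest linear sequence: 10 steps (steps 1 to 6, then 8 to 11)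

Steps most likely to fail

1. Step 10. The carbenoid may be diverted before it reaches the primary methoxy C–H bond: attack by the methoxy oxygen followed by a Stevens shift, or carbene dimerisation. Facial discrimination at the carbenoid carbon may also be too low. Fallback, independent of carbene chemistry: setting out from 11, the ring A methoxy group ortho to the ketone is cleaved selectively through chelation with MgI2 etherate (toluene, 80 °C) to give the 2-hydroxy deoxybenzoin F1. N,N-Dimethylformamide dimethyl acetal (toluene, 90 °C) then supplies C2 and closes ring C to the isoflavone F2. Asymmetric transfer hydrogenation with RuCl(p-cymene)[(S,S)-TsDPEN] or its enantiomer and HCO2H/Et3N reduces the C2–C3 double bond and then the ketone under dynamic kinetic resolution, giving the cis-(3S,4S)-isoflavan-4-ol F3. Oxidation with Dess–Martin periodinane (NaHCO3, CH2Cl2, 0 °C) leaves C3 untouched and returns to the route at 13.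

2. Step 2. At the temperature the rearrangement needs, the prenyl ether may fragment to phenol 1 and isoprene, some allyl may migrate on to the para position, and the product phenol may cyclise onto its new alkene. Fallback without a sigmatropic step: setting out from 1, ortho-selective bromination (NBS, catalytic iPr2NH, CH2Cl2, 0 °C) should give the 5-bromo phenol F4, and methylation (MeI, K2CO3, DMF) its methyl ether F5. A ligand-controlled γ-selective Suzuki–Miyaura coupling with 3,3-dimethylallylboronic acid pinacol ester (Pd(OAc)2, bulky dialkylbiarylphosphine, K3PO4, THF/H2O) then attaches the allyl unit through its disubstituted terminus and returns to the route at 5.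

3. Step 8. Oxidative addition into the electron-rich, ortho-silyloxy bromide may be slow, and under basic conditions a silyl group may be lost or transferred to the product enolate. Fallback that builds the ketone by acyl substitution: setting out from 8, palladium-catalysed coupling with the Reformatsky reagent made from 2-bromo-1-(morpholin-4-yl)ethanone and zinc (Pd(dba)2, P(tBu)3, THF, 25 °C), a neutral zinc enolate, should give the arylacetic morpholine amide F6. Commercial 4-bromo-3-methoxyphenol is silylated (TBSCl, imidazole, DMF) to aryl bromide F7, which bromine–lithium exchange (n-BuLi, THF, −78 °C) converts into aryllithium F8. Addition of F8 to F6 and collapse of the tetrahedral intermediate on work-up gives the ketone and returns to the route at 11.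

Further compounds
F1 | step 10 | 2-[2,3-bis(tert-butyldimethylsilyloxy)-4-methoxy-5-(2-methylbut-3-en-2-yl)phenyl]-1-[4-(tert-butyldimethylsilyloxy)-2-hydroxyphenyl]ethan-1-one | C=CC(C)(C)c1cc(CC(=O)c2ccc(O[Si](C)(C)C(C)(C)C)cc2O)c(O[Si](C)(C)C(C)(C)C)c(O[Si](C)(C)C(C)(C)C)c1OC
F2 | step 10 | 3-[2,3-bis(tert-butyldimethylsilyloxy)-4-methoxy-5-(2-methylbut-3-en-2-yl)phenyl]-7-(tert-butyldimethylsilyloxy)-4H-chromen-4-one | C=CC(C)(C)c1cc(C2=COc3cc(O[Si](C)(C)C(C)(C)C)ccc3C2=O)c(O[Si](C)(C)C(C)(C)C)c(O[Si](C)(C)C(C)(C)C)c1OC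
F3 | step 10 | (3S,4S)-3-[2,3-bis(tert-butyldimethylsilyloxy)-4-methoxy-5-(2-methylbut-3-en-2-yl)phenyl]-7-(tert-butyldimethylsilyloxy)-3,4-dihydro-2H-chromen-4-ol (cis) | C=CC(C)(C)c1cc([C@H]2COc3cc(O[Si](C)(C)C(C)(C)C)ccc3[C@H]2O)c(O[Si](C)(C)C(C)(C)C)c(O[Si](C)(C)C(C)(C)C)c1OC
F4 | step 2 | 5-bromo-2,2-dimethyl-1,3-benzodioxol-4-ol | CC1(C)Oc2ccc(Br)c(O)c2O1
F5 | step 2 | 5-bromo-4-methoxy-2,2-dimethyl-1,3-benzodioxole | COc1c(Br)ccc2OC(C)(C)Oc12
F6 | step 8 | 2-[2,3-bis(tert-butyldimethylsilyloxy)-4-methoxy-5-(2-methylbut-3-en-2-yl)phenyl]-1-(morpholin-4-yl)ethan-1-one | C=CC(C)(C)c1cc(CC(=O)N2CCOCC2)c(O[Si](C)(C)C(C)(C)C)c(O[Si](C)(C)C(C)(C)C)c1OC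
F7 | step 8 | (4-bromo-3-methoxyphenoxy)(tert-butyl)dimethylsilane | COc1cc(O[Si](C)(C)C(C)(C)C)ccc1Br
F8 | step 8 | [4-(tert-butyldimethylsilyloxy)-2-methoxyphenyl]lithium | [Li]c1ccc(O[Si](C)(C)C(C)(C)C)cc1OC
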